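Between 50.0 s and 80.0 s the alder run's monomer in chains climbs from 26.7 % to 49.3 % of the charge.

| flask | free monomer | initiator | remark | time |
|---|---|---|---|---|
| alder | 0.050 M | 0.94 mM | run made earlier |  |
| birch | 0.050 M | 0.70 mM | run made earlier |  |
| summer | 0.050 M | 1.4 mM |  | 4.0 min |
| noon | 0.080 M | 1.4 mM |  | 4.0 min |

| alder: time / s | alder: monomer in chains / % | birch: time / s | birch: monomer in chains / % |
|---|---|---|---|
| 15.0 | 3.1 | 15.0 | 2.0 |
| 30.0 | 8.9 | 30.0 | 9.7 |
| 50.0 | 26.7 | 50.0 | 21.9 |
| 60.0 | 35.3 | 60.0 | 27.5 |
| 80.0 | 49.3 | 80.0 | 39.3 |

(standard deviation of a reading: 1 percentage point)

- the average divides the monomer in chains by the number of chains begun, living and dead together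
- the numbers in the tables scatter by 1 percentage point (one standard deviation)
- the earlier runs do not show the number of chains; that part of a forecast is a guess

1. which of the two ends with the longer chains by the average number of monomer units in a chain (chains begun, living or dead) ("neither" if they lie within 10 %) (summer / noon / neither)
2. average number of monomer units in a chain (chains begun, living or dead) at the end, summer
3. average number of monomer units in a chain (chains begun, living or dead) at the end, noon

Taking the rest as free monomer, I read a pseudo-first-order loss of 0.0123 s⁻¹ in the alder run, and 0.00840 s⁻¹ over the same stretch of the birch run. These readings differ by a factor of 1.46 and the initiator charges by 1.34, so I let the rate follow the initiator charge. Scaled to 1.4 mM, it becomes 0.0183 s⁻¹. Over 4.0 min that leaves a fraction 0.0124 of the free monomer, hardly any. I use the same fraction for noon, though both runs had one monomer charge, so noon's higher charge is untested.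

Summer charges 35.7 units of free monomer per initiator, and noon 57.1; this charge ratio, free monomer charged per initiator charged, is what I carry. If every initiator begins one chain and all lost free monomer enters chains, the lengths are 35.3 and 56.4.

That first "if" is the weak link, and the readings show no chain count. So I reforge it: length equals charge ratio times the fraction of free monomer in chains, divided by the fraction of initiator used. With the fraction in chains held, unused initiator lengthens the chains. I commit to noon.

The forecast also says noon, with 35 for summer and 56 for noon: “The assumption of one chain per initiator is a guess, so a lower efficiency would give longer chains.”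

Summer ends at 85.4 units per chain and noon at 115, so noon has the longer chains.

    free monomer + initiator → living end + monomer in chains (k = 0.140 L mol⁻¹ s⁻¹)
    free monomer + living end → monomer in chains + living end, rate k2*[living end]*[free monomer] (k = 52.0 L mol⁻¹ s⁻¹)
    free monomer → uncatalysed product (k = 0.00280 s⁻¹)

At 4.00 min summer holds 0.33 % of its free monomer, the first charge to run out, and 65 % of its initiator. With 82.7 % of the free monomer in chains and 34.6 % of the initiator used, the charge ratio 35.7 becomes 85.4. A neighbour of noon charged with 8.4 × 10⁻⁴ M of initiator has a charge ratio of 95.2, puts 81.4 % of its free monomer in chains and uses 51.4 % of its initiator, so its chains average 151 units.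

The numbers in the tables come from a simulation with made-up constants, and the scatter is random.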